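1. Slowness comes first. The north-west run holds 1.6% of D at 0.500 min, and the west run 0% at 0.250 min.

| flask | Q | G | remark | time | volume of the second phase over the first |
|---|---|---|---|---|---|
| north-west | 2.1 M | 1.05 equiv | run made earlier |  |  |
| west | 1.5 M | 0.53 equiv | run made earlier |  |  |
| flask | 1.5 M | 1.05 equiv |  | 4.0 min | 1.0 |

| run | time / min | D / % |
|---|---|---|
| north-west | 0.500 | 1.6 |
| north-west | 1.00 | 4.0 |
| north-west | 1.33 | 5.5 |
| north-west | 2.00 | 13.0 |
| north-west | 2.50 | 14.4 |
| north-west | 3.00 | 14.5 |
| west | 0.250 | 0 |
| west | 0.833 | 0.9 |
| west | 1.33 | 1.8 |
| west | 2.50 | 6.3 |
| west | 3.00 | 7.1 |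

(standard deviation of a reading: 1 percentage point)

- in the second phase: G; everything else is in the first
- charges count per volume of the first phase; a concentration in a rate is the amount of a species over the volume of its own phase; every rate counts per litre of the first phase
- the earlier runs hold the two phases in the same ratio of volumes as the flask asked about

- how much D there is at 4.0 min, in percent of the Q charged
- the change that raises the amount of D at 4.0 min, in percent of the Q charged most ("none" if none brings more than 2 percentage points) (summer / midnight / none)
- amount of D at 4.0 min, in percent of the Q charged, after midnight

- summer: doubling the amount of G, all else as stated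
- midnight: doubling the transfer coefficient of G, all else as stated

2. On logarithms, the north-west readings climb as time to the power 1.51 up to 2.00 min. That curve starts flat and steepens.

3. The north-west run reads 13.0% at 2.00 min and 14.5% at 3.00 min, but each reading carries a scatter of 1 percentage point, so I read neither a knee nor a level from them. The west run reads 7.1% at 3.00 min, and from 1.33 min its readings climb as time to the power 1.69.

4. I take cG as the charged concentration of G: 2.21 M in the north-west run, 0.795 M in the west run. At 3.00 min the two runs give 0.700. This is n, the logarithm of the D ratio over the logarithm of the cG ratio at one time. The two runs also differ in Q, 2.1 M against 1.5 M, so n is a reading across both changes and no reaction order in G alone.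

5. The flask has cG of 1.58 M and the equivalents of the north-west run, so I scale from that run, and as a rough reckoning n puts the flask's D at 11.5% at 3.00 min. If it keeps rising like the west run, it reaches 18.6% at 4.0 min. I commit to the geometric middle, 14.6%.

6. Summer doubles cG with Q held, a move the two runs do not make, so I use n here as a rough guide: D multiplied by 1.62, a gain of 9.1 points. Midnight leaves cG as it is, so n gives me nothing there.

7. The forecast says 12.5% (10% to 15%), summer, and 13.5% (11.5% to 16%) after midnight: “Doubling G lifts the ceiling itself”.

8. The flask gives 16.9%. Summer adds 6.9 points, more than the 3.5 points of midnight. After midnight the flask holds 20.4%, above the forecast's 13.5%.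

    X ⇌ G, rate k1*([X] - [G]/K1) per volume of the first phase (partition coefficient = 1.50, kL = 0.00460 /s)
    Q + X → D (k = 0.00570 /M/s)
    X + D → L (k = 0.00920 /M/s)
    Q → Z (k = 2.30 × 10⁻⁶ /s)
    D → E (k = 0.00130 /s)

9. On this flask, n turns 16.9% into a summer gain of 11 points, against the simulated 6.9 points. With Q held, that simulated gain gives an exponent of 0.494, lower than n. The neighbouring flask has 0.38 M of Q at the same equivalents, so its cG is the flask's multiplied by 0.253. Then n gives 6.47% of D. That neighbouring flask stores 7.93% at 4.00 min, with 90% of its Q left.

The runs were generated by integration for substances that don't exist; noise was put on by code.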